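Cuts: C11=C12 and C11'=C12' (two Wittig olefinations around the C10 trienedial) give a ring A C15 phosphonium salt and a ring B C15 phosphonium salt; the ring A side chain is cut again at C8–C9 (syn-hydroalkynylation of ethyl but-2-ynoate).
Ring A is a cyclohex-3-en-1-ol: carbinol C3 is homoallylic to the C5=C6 double bond through C4, and olefinic C6 lies next to the gem-dimethyl carbon C1. This is the product pattern of an alkoxide-accelerated [1,3] shift of a 2-vinylcyclobutanol, so ring A is cut back to a cyclobutanol holding C3, C2, C1 and C6, with C5, its methyl and C4 as an isopropenyl group on C6.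
That cyclobutane is the [2+2] adduct of isobutylene (C1, C2, both C1 methyls) with an alkynyl(isopropenyl)ketene made from ethyl 2-bromo-3-methylbut-2-enoate and a silylacetylene.
Forward order: Sonogashira, ketene [2+2] to the cyclobutanone, CBS reduction, four-to-six ring expansion to ring A, alkyne unmasking, chain extension to the ring A C15 salt, Wittig with the C10 dial. Ring B comes from β-cyclocitral by Sharpless epoxidation, C5 Horner–Wadsworth–Emmons extension and epoxide hydrolysis; a final Wittig joins C25 and C15.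
Stereochemistry: C3 is set by the CBS reduction and carried on the migrating carbon through the ring expansion; C6' comes from the Sharpless epoxidation and C5' from anti opening of that epoxide by water. Double-bond geometry comes from E building blocks, one syn addition and E-selective tributylphosphonium Wittig reactions.

Key step: step 5

Assumption: ethyl 2-bromo-3-methylbut-2-enoate, the C10 trienedial and the C5 phosphonate (as its E isomer) are taken as catalogue compounds.

Step 1
Reactants: 1 ethyl 2-bromo-3-methylbut-2-enoate; 2 ethynyltri(propan-2-yl)silane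
Product: 3 ethyl 3-methyl-2-[(triisopropylsilyl)ethynyl]but-2-enoate
Conditions: PdCl2(PPh3)2 (3 mol %), CuI (5 mol %), Et3N, THF, 50 °C
Reagents that add atoms: none
Why: Sonogashira coupling of an electron-poor vinyl bromide with a terminal alkyne should give the 2-alkynyl enoate, and the β,β-dimethyl alkene has no geometry to lose.

Step 2
Reactants: 3 ethyl 3-methyl-2-[(triisopropylsilyl)ethynyl]but-2-enoate
Product: 4 3-methyl-2-[(triisopropylsilyl)ethynyl]but-2-enoic acid
Conditions: LiOH·H2O, THF/MeOH/H2O, 50 °C; then 1 M HCl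
Reagents that add atoms: lithium hydroxide, [Li+].[OH-]
Why: Saponification of the hindered ester should proceed on warming, and the bulky silyl–alkyne bond is expected to survive hydroxide.

Step 3
Reactants: 4 3-methyl-2-[(triisopropylsilyl)ethynyl]but-2-enoic acid; 5 2-methylpropene (isobutylene)
Product: 8 rac-3,3-dimethyl-2-(prop-1-en-2-yl)-2-[(triisopropylsilyl)ethynyl]cyclobutan-1-one, via acid chloride 6 (not isolated), via vinylketene 7 (not isolated)
Conditions: (COCl)2, DMF (cat.), CH2Cl2, 0 → 25 °C, evaporate; then 5 (10 equiv), Et3N (1.2 equiv, slow addition), CH2Cl2, sealed vessel, 40 °C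
Reagents that add atoms: none
Why: Oxalyl chloride gives 6, Et3N removes a γ-methyl proton with loss of chloride (1,4-dehydrochlorination) to form 7, and ketene–alkene [2+2] cycloaddition should join the ketene carbonyl carbon to the CH2 end and the ketene α-carbon to the dimethyl-substituted end of isobutylene, the usual regiochemistry with 1,1-disubstituted alkenes; the product is racemic.

Step 4
Reactants: 8 rac-3,3-dimethyl-2-(prop-1-en-2-yl)-2-[(triisopropylsilyl)ethynyl]cyclobutan-1-one
Product: 9 (1R)-3,3-dimethyl-2-(prop-1-en-2-yl)-2-[(triisopropylsilyl)ethynyl]cyclobutan-1-ol as both C2 epimers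
Conditions: (S)-2-methyl-CBS-oxazaborolidine (20 mol %), catecholborane (1.5 equiv), toluene, −78 °C; then MeOH, aq. NaHCO3
Reagents that add atoms: none
Why: Corey–Bakshi–Shibata reduction: the (S)-oxazaborolidine should bind the ketone anti to the fully substituted α-carbon (the large flank) and deliver hydride to give the (1R)-carbinol in both C2 epimers under catalyst control, while catecholborane at −78 °C should leave alkene and alkyne untouched.

Step 5
Reactants: 9 (1R)-3,3-dimethyl-2-(prop-1-en-2-yl)-2-[(triisopropylsilyl)ethynyl]cyclobutan-1-ol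
Product: 12 (1R)-3,5,5-trimethyl-4-[(triisopropylsilyl)ethynyl]cyclohex-3-en-1-ol, via potassium cyclobutanolate 10 (not isolated), via potassium cyclohexenolate 11 (not isolated)
Conditions: KH (1.2 equiv), THF, 0 → 25 °C; then H2O
Reagents that add atoms: none
Why: KH turns 9 into alkoxide 10, whose oxyanion weakens the adjacent ring bond to the quaternary carbon so that the carbinol carbon shifts from that carbon to the CH2 end of the isopropenyl group ([1,3] sigmatropic shift, suprafacial on the allyl unit with inversion at the migrating carbon) while the double bond moves into the ring, giving alkoxide 11. The closest known reaction type is the alkoxide-accelerated rearrangement of 2-vinylcyclobutanol salts to cyclohex-3-en-1-ols. The six-membered ring closes by C–C bond formation between the carbinol carbon and the olefin terminus as the four-membered ring opens, a two-carbon ring expansion driven by cyclobutane strain and by the vinyl and alkynyl groups that stabilise charge at the carbon being left. No stereocentre is created: the carbinol centre set by the catalyst in step 4 becomes C3 of ring A, inversion at the migrating carbon mapping (1R)-9 onto (1R)-12, and the quaternary centre is erased so that both epimers of 9 converge on one product. The step needs cleavage of the bond to the quaternary carbon and not of the bond to the ring CH2, secured because only the former leaves a stabilised allyl–propargyl terminus, and bonding at the isopropenyl CH2 and not at the alkyne end, secured because the latter would demand an allene inside a six-membered ring. It also needs fidelity at the migrating carbon, for which a contact ion pair in THF without crown ether and the lowest workable temperature are chosen.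

Step 6
Reactants: 12 (1R)-3,5,5-trimethyl-4-[(triisopropylsilyl)ethynyl]cyclohex-3-en-1-ol
Product: 13 (1R)-4-ethynyl-3,5,5-trimethylcyclohex-3-en-1-ol
Conditions: Bu4NF (1.2 equiv), THF, 0 → 25 °C
Reagents that add atoms: none
Why: Fluoride-induced protodesilylation of the alkynylsilane should free the terminal alkyne without touching the secondary alcohol or the stereocentre.

Step 7
Reactants: 13 (1R)-4-ethynyl-3,5,5-trimethylcyclohex-3-en-1-ol; 14 ethyl but-2-ynoate
Product: 15 ethyl (2E)-5-[(4R)-4-hydroxy-2,6,6-trimethylcyclohex-1-en-1-yl]-3-methylpent-2-en-4-ynoate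
Conditions: Pd(OAc)2 (3 mol %), tris(2,6-dimethoxyphenyl)phosphine (3 mol %), THF, 25 °C
Reagents that add atoms: none
Why: Palladium-catalysed cross-addition of a terminal alkyne to an alkynoate (hydroalkynylation): the alkynylpalladium hydride should add syn across 14 with the alkynyl group at the β-carbon, which fixes the 9E geometry and tolerates the free hydroxyl.

Step 8
Reactants: 15 ethyl (2E)-5-[(4R)-4-hydroxy-2,6,6-trimethylcyclohex-1-en-1-yl]-3-methylpent-2-en-4-ynoate
Product: 16 (1R)-4-[(3E)-5-hydroxy-3-methylpent-3-en-1-yn-1-yl]-3,5,5-trimethylcyclohex-3-en-1-ol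
Conditions: i-Bu2AlH (3.5 equiv), CH2Cl2, −78 °C; then aq. potassium sodium tartrate
Reagents that add atoms: none
Why: 1,2-Reduction of the conjugated ester by the aluminium hydride at low temperature should give the allylic alcohol with the enyne and its E geometry intact.

Step 9
Reactants: 16 (1R)-4-[(3E)-5-hydroxy-3-methylpent-3-en-1-yn-1-yl]-3,5,5-trimethylcyclohex-3-en-1-ol
Product: 18 tributyl{(2E)-5-[(4R)-4-hydroxy-2,6,6-trimethylcyclohex-1-en-1-yl]-3-methylpent-2-en-4-yn-1-yl}phosphonium bromide, via allylic bromide 17 (not isolated)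
Conditions: CBr4 (1.05 equiv), PBu3 (2.2 equiv), CH2Cl2, −30 → 25 °C
Reagents that add atoms: tributylphosphine, CCCCP(CCCC)CCCC; carbon tetrabromide, BrC(Br)(Br)Br
Why: Appel bromination should select the primary allylic hydroxyl over the hindered secondary ring hydroxyl, and SN2 quaternisation of 17 by the excess phosphine under non-ionising conditions should keep the 9E geometry.

Step 10
Reactants: 18 tributyl{(2E)-5-[(4R)-4-hydroxy-2,6,6-trimethylcyclohex-1-en-1-yl]-3-methylpent-2-en-4-yn-1-yl}phosphonium bromide; 19 (2E,4E,6E)-2,7-dimethylocta-2,4,6-trienedial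
Product: 21 (2E,4E,6E,8E,10E)-13-[(4R)-4-hydroxy-2,6,6-trimethylcyclohex-1-en-1-yl]-2,7,11-trimethyltrideca-2,4,6,8,10-pentaen-12-ynal, via phosphorus ylide 20 (not isolated)
Conditions: NaN(SiMe3)2 (1.05 equiv), THF, −78 °C, 5 min; then transfer into 19 (3 equiv), THF, −78 → −20 °C, dark
Reagents that add atoms: none
Why: Wittig olefination: allylic tributylphosphonium ylides should give the E C11=C12 bond, the excess dial limits reaction to one formyl group, and making and using 20 at −78 °C gives the delocalised ylide no time to lose the 9E geometry.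

Step 11
Reactants: 22 2,6,6-trimethylcyclohex-1-ene-1-carbaldehyde (β-cyclocitral)
Product: 23 (2,6,6-trimethylcyclohex-1-en-1-yl)methanol (β-cyclogeraniol)
Conditions: NaBH4, MeOH, 0 °C
Reagents that add atoms: none
Why: Borohydride 1,2-reduction of the hindered enal should give the allylic alcohol needed for directed epoxidation.

Step 12
Reactants: 23 (2,6,6-trimethylcyclohex-1-en-1-yl)methanol
Product: 24 [(1S,6S)-2,2,6-trimethyl-7-oxabicyclo[4.1.0]heptan-1-yl]methanol
Conditions: Ti(OiPr)4 (10 mol %), L-(+)-diethyl tartrate (12 mol %), t-BuOOH (2 equiv), 4 Å molecular sieves, CH2Cl2, −20 °C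
Reagents that add atoms: tert-butyl hydroperoxide, CC(C)(C)OO
Why: Sharpless asymmetric epoxidation: the titanium complex of L-(+)-diethyl tartrate should deliver oxygen to the same face of the allylic alcohol as in the geraniol to (2S,3S)-epoxygeraniol case, setting C6' and the cis-related C5' oxygen in one event.

Step 13
Reactants: 24 [(1S,6S)-2,2,6-trimethyl-7-oxabicyclo[4.1.0]heptan-1-yl]methanol
Product: 25 (1R,6S)-2,2,6-trimethyl-7-oxabicyclo[4.1.0]heptane-1-carbaldehyde
Conditions: Dess–Martin periodinane, pyridine (buffer), CH2Cl2, 0 → 25 °C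
Reagents that add atoms: none
Why: Dess–Martin oxidation under buffered conditions should give the non-enolisable epoxy aldehyde without opening the epoxide; the descriptor at C1 changes only through the priority rules.

Step 14
Reactants: 25 (1R,6S)-2,2,6-trimethyl-7-oxabicyclo[4.1.0]heptane-1-carbaldehyde; 26 ethyl (2E)-4-(diethoxyphosphoryl)-3-methylbut-2-enoate
Product: 28 ethyl (2E,4E)-3-methyl-5-[(1R,6S)-2,2,6-trimethyl-7-oxabicyclo[4.1.0]heptan-1-yl]penta-2,4-dienoate, via sodium phosphonate anion 27 (not isolated)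
Conditions: NaH (1.0 equiv to 26), THF, 0 °C; then 25, 0 → 25 °C
Reagents that add atoms: none
Why: Horner–Wadsworth–Emmons olefination of the hindered aldehyde should form the C7'=C8' bond E, and any 2Z isomer arising from the delocalised anion is removed by chromatography.

Step 15
Reactants: 28 ethyl (2E,4E)-3-methyl-5-[(1R,6S)-2,2,6-trimethyl-7-oxabicyclo[4.1.0]heptan-1-yl]penta-2,4-dienoate
Product: 29 ethyl (2E,4E)-5-[(1R,2R)-1,2-dihydroxy-2,6,6-trimethylcyclohexyl]-3-methylpenta-2,4-dienoate
Conditions: HClO4 (cat.), THF/H2O, 0 → 25 °C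
Reagents that add atoms: water, O
Why: Acid-catalysed epoxide hydrolysis: water should attack the methyl-bearing carbon C5' anti to the breaking C–O bond, because ionisation at C6' is disfavoured by the electron-poor dienoate, so inversion at C5' and retention at C6' give the trans (5'R,6'R)-diol.

Step 16
Reactants: 29 ethyl (2E,4E)-5-[(1R,2R)-1,2-dihydroxy-2,6,6-trimethylcyclohexyl]-3-methylpenta-2,4-dienoate
Product: 30 (1R,2R)-1-[(1E,3E)-5-hydroxy-3-methylpenta-1,3-dien-1-yl]-2,6,6-trimethylcyclohexane-1,2-diol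
Conditions: i-Bu2AlH (5 equiv), CH2Cl2, −78 → −40 °C; then aq. potassium sodium tartrate
Reagents that add atoms: none
Why: Aluminium hydride reduction of the dienoate should give the primary allylic alcohol, and the tertiary hydroxyls only consume hydride as alkoxides and return on work-up.

Step 17
Reactants: 30 (1R,2R)-1-[(1E,3E)-5-hydroxy-3-methylpenta-1,3-dien-1-yl]-2,6,6-trimethylcyclohexane-1,2-diol
Product: 32 tributyl{(2E,4E)-5-[(1R,2R)-1,2-dihydroxy-2,6,6-trimethylcyclohexyl]-3-methylpenta-2,4-dien-1-yl}phosphonium bromide, via allylic bromide 31 (not isolated)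
Conditions: CBr4 (1.05 equiv), PBu3 (2.2 equiv), CH2Cl2, −30 → 25 °C
Reagents that add atoms: tributylphosphine, CCCCP(CCCC)CCCC; carbon tetrabromide, BrC(Br)(Br)Br
Why: Appel bromination should touch only the primary allylic hydroxyl, and quaternisation by the excess phosphine under neutral conditions avoids the acid that would ionise the tertiary allylic C6' hydroxyl.

Step 18
Reactants: 32 tributyl{(2E,4E)-5-[(1R,2R)-1,2-dihydroxy-2,6,6-trimethylcyclohexyl]-3-methylpenta-2,4-dien-1-yl}phosphonium bromide; 21 (2E,4E,6E,8E,10E)-13-[(4R)-4-hydroxy-2,6,6-trimethylcyclohex-1-en-1-yl]-2,7,11-trimethyltrideca-2,4,6,8,10-pentaen-12-ynal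
Product: 34 (3R,5'R,6'R)-7,8-didehydro-5',6'-dihydro-β,β-carotene-3,5',6'-triol (CNP0289733.1), via phosphorus ylide 33 (not isolated)
Conditions: NaN(SiMe3)2 (1.05 equiv), THF, −78 °C; then 21, −78 → 0 °C, dark, argon
Reagents that add atoms: none
Why: Wittig olefination of the C25 aldehyde with the allylic tributylphosphonium ylide should close the C11'=C12' bond E without protecting groups, and no thermal or iodine isomerisation is applied, so the 9E enyne geometry is kept.

Compound list
1 | ethyl 2-bromo-3-methylbut-2-enoate | CCOC(=O)C(Br)=C(C)C | starting material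
2 | ethynyltri(propan-2-yl)silane | C#C[Si](C(C)C)(C(C)C)C(C)C | starting material
3 | ethyl 3-methyl-2-[(triisopropylsilyl)ethynyl]but-2-enoate | CCOC(=O)C(C#C[Si](C(C)C)(C(C)C)C(C)C)=C(C)C | intermediate
4 | 3-methyl-2-[(triisopropylsilyl)ethynyl]but-2-enoic acid | OC(=O)C(C#C[Si](C(C)C)(C(C)C)C(C)C)=C(C)C | intermediate
5 | 2-methylpropene (isobutylene) | CC(C)=C | starting material
6 | 3-methyl-2-[(triisopropylsilyl)ethynyl]but-2-enoyl chloride | ClC(=O)C(C#C[Si](C(C)C)(C(C)C)C(C)C)=C(C)C | intermediate
7 | 3-methyl-2-[(triisopropylsilyl)ethynyl]buta-1,3-dien-1-one (vinylketene) | O=C=C(C#C[Si](C(C)C)(C(C)C)C(C)C)C(C)=C | intermediate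
8 | rac-3,3-dimethyl-2-(prop-1-en-2-yl)-2-[(triisopropylsilyl)ethynyl]cyclobutan-1-one | O=C1CC(C)(C)C1(C#C[Si](C(C)C)(C(C)C)C(C)C)C(C)=C | intermediate
9 | (1R)-3,3-dimethyl-2-(prop-1-en-2-yl)-2-[(triisopropylsilyl)ethynyl]cyclobutan-1-ol, both C2 epimers | O[C@@H]1CC(C)(C)C1(C#C[Si](C(C)C)(C(C)C)C(C)C)C(C)=C | intermediate
10 | potassium (1R)-3,3-dimethyl-2-(prop-1-en-2-yl)-2-[(triisopropylsilyl)ethynyl]cyclobutan-1-olate | [K+].[O-][C@@H]1CC(C)(C)C1(C#C[Si](C(C)C)(C(C)C)C(C)C)C(C)=C | intermediate
11 | potassium (1R)-3,5,5-trimethyl-4-[(triisopropylsilyl)ethynyl]cyclohex-3-en-1-olate | CC1=C(C#C[Si](C(C)C)(C(C)C)C(C)C)C(C)(C)C[C@H]([O-])C1.[K+] | intermediate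
12 | (1R)-3,5,5-trimethyl-4-[(triisopropylsilyl)ethynyl]cyclohex-3-en-1-ol | CC1=C(C#C[Si](C(C)C)(C(C)C)C(C)C)C(C)(C)C[C@H](O)C1 | intermediate
13 | (1R)-4-ethynyl-3,5,5-trimethylcyclohex-3-en-1-ol | CC1=C(C#C)C(C)(C)C[C@H](O)C1 | intermediate
14 | ethyl but-2-ynoate | CC#CC(=O)OCC | starting material
15 | ethyl (2E)-5-[(4R)-4-hydroxy-2,6,6-trimethylcyclohex-1-en-1-yl]-3-methylpent-2-en-4-ynoate | CC1=C(C#C/C(C)=C/C(=O)OCC)C(C)(C)C[C@H](O)C1 | intermediate
16 | (1R)-4-[(3E)-5-hydroxy-3-methylpent-3-en-1-yn-1-yl]-3,5,5-trimethylcyclohex-3-en-1-ol | CC1=C(C#C/C(C)=C/CO)C(C)(C)C[C@H](O)C1 | intermediate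
17 | (1R)-4-[(3E)-5-bromo-3-methylpent-3-en-1-yn-1-yl]-3,5,5-trimethylcyclohex-3-en-1-ol | CC1=C(C#C/C(C)=C/CBr)C(C)(C)C[C@H](O)C1 | intermediate
18 | tributyl{(2E)-5-[(4R)-4-hydroxy-2,6,6-trimethylcyclohex-1-en-1-yl]-3-methylpent-2-en-4-yn-1-yl}phosphonium bromide | CC1=C(C#C/C(C)=C/C[P+](CCCC)(CCCC)CCCC)C(C)(C)C[C@H](O)C1.[Br-] | intermediate
19 | (2E,4E,6E)-2,7-dimethylocta-2,4,6-trienedial | O=C/C(C)=C/C=C/C=C(C)/C=O | starting material
20 | tributyl{(2E)-5-[(4R)-4-hydroxy-2,6,6-trimethylcyclohex-1-en-1-yl]-3-methylpent-2-en-4-yn-1-ylidene}phosphorane | CC1=C(C#C/C(C)=C/C=P(CCCC)(CCCC)CCCC)C(C)(C)C[C@H](O)C1 | intermediate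
21 | (2E,4E,6E,8E,10E)-13-[(4R)-4-hydroxy-2,6,6-trimethylcyclohex-1-en-1-yl]-2,7,11-trimethyltrideca-2,4,6,8,10-pentaen-12-ynal | CC1=C(C#C/C(C)=C/C=C/C(C)=C/C=C/C=C(C)/C=O)C(C)(C)C[C@H](O)C1 | intermediate
22 | 2,6,6-trimethylcyclohex-1-ene-1-carbaldehyde (β-cyclocitral) | CC1=C(C=O)C(C)(C)CCC1 | starting material
23 | (2,6,6-trimethylcyclohex-1-en-1-yl)methanol | CC1=C(CO)C(C)(C)CCC1 | intermediate
24 | [(1S,6S)-2,2,6-trimethyl-7-oxabicyclo[4.1.0]heptan-1-yl]methanol | OC[C@]12O[C@@]1(C)CCCC2(C)C | intermediate
25 | (1R,6S)-2,2,6-trimethyl-7-oxabicyclo[4.1.0]heptane-1-carbaldehyde | O=C[C@]12O[C@@]1(C)CCCC2(C)C | intermediate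
26 | ethyl (2E)-4-(diethoxyphosphoryl)-3-methylbut-2-enoate | CCOC(=O)/C=C(\C)CP(=O)(OCC)OCC | starting material
27 | sodium salt of the C4 carbanion of 26 | CCOC(=O)/C=C(\C)[CH-]P(=O)(OCC)OCC.[Na+] | intermediate
28 | ethyl (2E,4E)-3-methyl-5-[(1R,6S)-2,2,6-trimethyl-7-oxabicyclo[4.1.0]heptan-1-yl]penta-2,4-dienoate | CCOC(=O)/C=C(C)/C=C/[C@]12O[C@@]1(C)CCCC2(C)C | intermediate
29 | ethyl (2E,4E)-5-[(1R,2R)-1,2-dihydroxy-2,6,6-trimethylcyclohexyl]-3-methylpenta-2,4-dienoate | CCOC(=O)/C=C(C)/C=C/[C@@]1(O)C(C)(C)CCC[C@@]1(C)O | intermediate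
30 | (1R,2R)-1-[(1E,3E)-5-hydroxy-3-methylpenta-1,3-dien-1-yl]-2,6,6-trimethylcyclohexane-1,2-diol | OC/C=C(C)/C=C/[C@@]1(O)C(C)(C)CCC[C@@]1(C)O | intermediate
31 | (1R,2R)-1-[(1E,3E)-5-bromo-3-methylpenta-1,3-dien-1-yl]-2,6,6-trimethylcyclohexane-1,2-diol | BrC/C=C(C)/C=C/[C@@]1(O)C(C)(C)CCC[C@@]1(C)O | intermediate
32 | tributyl{(2E,4E)-5-[(1R,2R)-1,2-dihydroxy-2,6,6-trimethylcyclohexyl]-3-methylpenta-2,4-dien-1-yl}phosphonium bromide | CCCC[P+](CCCC)(CCCC)C/C=C(C)/C=C/[C@@]1(O)C(C)(C)CCC[C@@]1(C)O.[Br-] | intermediate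
33 | tributyl{(2E,4E)-5-[(1R,2R)-1,2-dihydroxy-2,6,6-trimethylcyclohexyl]-3-methylpenta-2,4-dien-1-ylidene}phosphorane | CCCCP(CCCC)(CCCC)=C/C=C(C)/C=C/[C@@]1(O)C(C)(C)CCC[C@@]1(C)O | intermediate
34 | (3R,5'R,6'R)-7,8-didehydro-5',6'-dihydro-β,β-carotene-3,5',6'-triol (CNP0289733.1) | CC1=C(C#C/C(C)=C/C=C/C(C)=C/C=C/C=C(C)/C=C/C=C(C)/C=C/[C@@]2(O)C(C)(C)CCC[C@@]2(C)O)C(C)(C)C[C@H](O)C1 | target

Total steps: 18. Longest linear sequence: 11 steps (steps 1 to 10, then step 18).

Steps most likely to fail

Step 5. The alkoxide may open reversibly to an aldehyde and a delocalised allyl–propargyl carbanion before the six-membered ring closes, so that configuration at the migrating carbinol carbon is lost (or transferred with retention) and ring A forms with eroded enantiomeric purity. The fallback secures C3 by enzymatic kinetic resolution instead of chirality transfer. It sets out from 12 of insufficient enantiomeric purity. Burkholderia cepacia lipase and vinyl acetate in tert-butyl methyl ether should acylate the (1R)-alcohol faster, on the usual empirical model for lipase acylation of secondary alcohols with the gem-dimethyl flank as the large group, giving (1R)-3,5,5-trimethyl-4-[(triisopropylsilyl)ethynyl]cyclohex-3-en-1-yl acetate F1. The slower (1S)-3,5,5-trimethyl-4-[(triisopropylsilyl)ethynyl]cyclohex-3-en-1-ol F2 is removed by chromatography. K2CO3 in methanol then cleaves F1 and the route is rejoined at enantiopure 12.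

Step 3. The vinylketene may dimerise or oligomerise faster than it adds to the weakly nucleophilic, volatile alkene. The fallback uses the more electrophilic keteniminium form of the [2+2] cycloaddition. It sets out from acid chloride 6, which with dimethylamine gives N,N-dimethyl-3-methyl-2-[(triisopropylsilyl)ethynyl]but-2-enamide F3. Tf2O and 2,4,6-collidine in 1,2-dichloroethane should convert F3 into N-methyl-N-{3-methyl-2-[(triisopropylsilyl)ethynyl]buta-1,3-dien-1-ylidene}methanaminium trifluoromethanesulfonate F4. This adds isobutylene 5 to give N-{3,3-dimethyl-2-(prop-1-en-2-yl)-2-[(triisopropylsilyl)ethynyl]cyclobutylidene}-N-methylmethanaminium trifluoromethanesulfonate F5. Aqueous NaHCO3 hydrolyses F5 and the route is rejoined at cyclobutanone 8.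

Step 15. Ionisation may occur at the allylic ring carbon C6' instead of attack at C5', with loss of regio- and stereocontrol or ring closure of the C5' oxygen onto the diene. The fallback hydrolyses the epoxide one stage earlier, where the adjacent formyl group forbids ionisation at C6'. It sets out from epoxy aldehyde 25, which with dilute HClO4 in aqueous THF should give (1R,2R)-1,2-dihydroxy-2,6,6-trimethylcyclohexane-1-carbaldehyde F6. Horner–Wadsworth–Emmons reaction of F6 with anion 27, made with exactly one equivalent of NaH so that the tertiary hydroxyls stay protonated and retro-aldol cleavage is avoided, rejoins the route at 29.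

Further compounds
F1 | step 5 | (1R)-3,5,5-trimethyl-4-[(triisopropylsilyl)ethynyl]cyclohex-3-en-1-yl acetate | CC1=C(C#C[Si](C(C)C)(C(C)C)C(C)C)C(C)(C)C[C@H](OC(C)=O)C1
F2 | step 5 | (1S)-3,5,5-trimethyl-4-[(triisopropylsilyl)ethynyl]cyclohex-3-en-1-ol | CC1=C(C#C[Si](C(C)C)(C(C)C)C(C)C)C(C)(C)C[C@@H](O)C1
F3 | step 3 | N,N-dimethyl-3-methyl-2-[(triisopropylsilyl)ethynyl]but-2-enamide | CN(C)C(=O)C(C#C[Si](C(C)C)(C(C)C)C(C)C)=C(C)C
F4 | step 3 | N-methyl-N-{3-methyl-2-[(triisopropylsilyl)ethynyl]buta-1,3-dien-1-ylidene}methanaminium trifluoromethanesulfonate | C[N+](C)=C=C(C#C[Si](C(C)C)(C(C)C)C(C)C)C(C)=C.[O-]S(=O)(=O)C(F)(F)F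
F5 | step 3 | N-{3,3-dimethyl-2-(prop-1-en-2-yl)-2-[(triisopropylsilyl)ethynyl]cyclobutylidene}-N-methylmethanaminium trifluoromethanesulfonate | C[N+](C)=C1CC(C)(C)C1(C#C[Si](C(C)C)(C(C)C)C(C)C)C(C)=C.[O-]S(=O)(=O)C(F)(F)F
F6 | step 15 | (1R,2R)-1,2-dihydroxy-2,6,6-trimethylcyclohexane-1-carbaldehyde | O=C[C@@]1(O)C(C)(C)CCC[C@@]1(C)O
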